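**Retrosynthetic overview**

1. Target 15 comes from the protected styrenyl oxane 14 by one hydrogenation/hydrogenolysis. The alkene of 14 comes from a Wittig reaction of oxane-2-carbaldehyde 10 with the ring A benzyl ylide.
2. Aldehyde 10 comes from ester 9, and 9 from dihydropyran 8 by face-selective hydrogenation, which sets the third ring stereocentre.
3. Feature on which the strategy rests: in the oxane of the target, C2 (bearing ring B) and C3 are a styrene unit, while O1, C6, C5 and the oxygenated C4 are a 4-alkoxy-1-oxadiene whose C6 ester stands for the first carbon of the arylethyl chain. Dihydropyran 8 is therefore made by [4+2] cycloaddition of oxadiene 4 with styrene 7, forming O1–C2 and C3–C4 with aryl and C4–O cis.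
4. Oxadiene 4 comes from benzyl vinyl ether and ethyl chlorooxoacetate. Styrene 7 comes from 5-hydroxyvanillin, with the catechol tied into a diphenylmethylene ketal so that the oxygen para to the vinyl group stays conjugated.
5. Ring order: the protecting benzodioxole ring (step 2), then the oxane ring (step 4), which is the only skeletal ring made.

Key step: step 4

Assumption: the ligand enantiomer in step 4 is chosen from the square-planar chelate model of divalent copper bis(oxazoline) complexes with 1,2-dicarbonyl substrates; if a styrene were to add to the other face, the (S,S) ligand would be used in the same way. "t-Bu-box" means 2,2'-isopropylidenebis(4-tert-butyl-2-oxazoline).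

**Route**

Step 1
Reactants: 1 benzyl vinyl ether; 2 ethyl chlorooxoacetate
Product: 4 ethyl (E)-4-(benzyloxy)-2-oxobut-3-enoate, via ethyl 4-(benzyloxy)-4-chloro-2-oxobutanoate 3 (not isolated)
Conditions: 1 (1.5 equiv), CH2Cl2, 0 °C to rt; then Et3N, 0 °C
Reagents that add atoms: none
Why: Electrophilic acylation of the enol ether at its CH2 terminus gives the α-chloro ether, and base-induced loss of HCl gives the conjugated (E)-β-alkoxy enone, the standard acylation of vinyl ethers with oxalyl chloride derivatives.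

Step 2
Reactants: 5 3,4-dihydroxy-5-methoxybenzaldehyde (5-hydroxyvanillin)
Product: 6 7-methoxy-2,2-diphenyl-1,3-benzodioxole-5-carbaldehyde
Conditions: Ph2CCl2, K2CO3, MeCN, 60 °C
Reagents that add atoms: dichlorodiphenylmethane, ClC(Cl)(c1ccccc1)c1ccccc1
Why: Double substitution of the geminal dichloride by the two adjacent phenoxides closes the five-membered diphenylmethylene ketal of the catechol; only the catechol pair can form it, and the methyl ether and aldehyde are untouched.

Step 3
Reactants: 6 7-methoxy-2,2-diphenyl-1,3-benzodioxole-5-carbaldehyde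
Product: 7 6-ethenyl-4-methoxy-2,2-diphenyl-1,3-benzodioxole
Conditions: Ph3PCH3Br, KOtBu, THF, 0 °C to rt
Reagents that add atoms: methyltriphenylphosphonium bromide, C[P+](c1ccccc1)(c1ccccc1)c1ccccc1.[Br-]
Why: Wittig methylenation of an aromatic aldehyde with the non-stabilised ylide; the ketal is stable to base.

Step 4
Reactants: 4 ethyl (E)-4-(benzyloxy)-2-oxobut-3-enoate; 7 6-ethenyl-4-methoxy-2,2-diphenyl-1,3-benzodioxole
Product: 8 ethyl (2S,4S)-4-(benzyloxy)-2-(7-methoxy-2,2-diphenyl-1,3-benzodioxol-5-yl)-3,4-dihydro-2H-pyran-6-carboxylate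
Conditions: [Cu((R,R)-t-Bu-box)](SbF6)2 (10 mol%, from CuCl2, AgSbF6 and the ligand), 4 Å MS, CH2Cl2, −20 °C to rt
Reagents that add atoms: none
Why: Proposed new method: the cationic divalent copper centre chelates the ketone and ester carbonyls of 4 in the plane of the ligand, which lowers the LUMO of the 1-oxadiene; the CH2 terminus of 7 then bonds to C4 of the oxadiene while the ketone oxygen closes onto the developing benzylic cation, which the coplanar para oxygen of the benzodioxole stabilises. The closest known reaction type is the inverse-demand hetero-Diels–Alder reaction of 4-alkoxy-2-oxobut-3-enoates with enol ethers under copper bis(oxazoline) catalysis; a styrene is a weaker nucleophile than an enol ether, which is why the more Lewis-acidic hexafluoroantimonate complex is used and why the catechol is held in a planar dioxole and not as two benzyl ethers, of which the para one would be twisted out of conjugation by its two ortho neighbours. The dihydropyran closes in the [4+2] mode through an asynchronous six-membered transition state, the C3–C4 bond leading and the O1–C2 bond following. C4 is set by the ligand: in the square-planar chelate a tert-butyl group of the (R,R) ligand covers one face of the oxadiene, so that the alkene should add to the si face of C4 and give the (4S) centre. C2 is set relative to C4 by endo placement of the aryl group over the chelated dicarbonyl, which gives the 2,4-cis adduct. The step needs regiochemistry, secured by the matched polarisation of the two partners, and suppression of cationic oligomerisation of the styrene, for which 4 is kept in excess and 7 is added slowly.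

Step 5
Reactants: 8 ethyl (2S,4S)-4-(benzyloxy)-2-(7-methoxy-2,2-diphenyl-1,3-benzodioxol-5-yl)-3,4-dihydro-2H-pyran-6-carboxylate
Product: 9 ethyl (2R,4S,6S)-4-(benzyloxy)-6-(7-methoxy-2,2-diphenyl-1,3-benzodioxol-5-yl)oxane-2-carboxylate
Conditions: H2 (3 atm), 5% Rh/Al2O3, EtOAc, rt
Reagents that add atoms: none
Why: Heterogeneous syn hydrogenation of the enol ether double bond from the face opposite the cis aryl and benzyloxy groups should place the ester on their side and give the all-equatorial (2R) ester, which is also the thermodynamic epimer; rhodium on alumina is chosen because it reduces alkenes without hydrogenolysis of the allylic benzyl ether or the ketal.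

Step 6
Reactants: 9 ethyl (2R,4S,6S)-4-(benzyloxy)-6-(7-methoxy-2,2-diphenyl-1,3-benzodioxol-5-yl)oxane-2-carboxylate
Product: 10 (2R,4S,6S)-4-(benzyloxy)-6-(7-methoxy-2,2-diphenyl-1,3-benzodioxol-5-yl)oxane-2-carbaldehyde
Conditions: i-Bu2AlH (1.1 equiv), CH2Cl2, −78 °C; aq. KNaC4H4O6
Reagents that add atoms: none
Why: Partial reduction of an α-alkoxy ester; the tetrahedral aluminium hemiacetal is held by chelation to the ring oxygen at −78 °C and collapses to the aldehyde only on work-up.

Step 7
Reactants: 11 4-(benzyloxy)-3-methoxybenzyl alcohol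
Product: 12 [4-(benzyloxy)-3-methoxybenzyl]triphenylphosphonium bromide
Conditions: PPh3·HBr, MeCN, reflux
Reagents that add atoms: triphenylphosphine hydrobromide, [Br-].c1ccc(cc1)[PH+](c1ccccc1)c1ccccc1
Why: Direct conversion of an electron-rich benzylic alcohol into its phosphonium salt; protonation and loss of water give a benzylic cation stabilised by the para oxygen, which triphenylphosphine captures.

Step 8
Reactants: 10 (2R,4S,6S)-4-(benzyloxy)-6-(7-methoxy-2,2-diphenyl-1,3-benzodioxol-5-yl)oxane-2-carbaldehyde; 12 [4-(benzyloxy)-3-methoxybenzyl]triphenylphosphonium bromide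
Product: 14 (2R,4R,6S)-4-(benzyloxy)-2-{2-[4-(benzyloxy)-3-methoxyphenyl]ethenyl}-6-(7-methoxy-2,2-diphenyl-1,3-benzodioxol-5-yl)oxane (E/Z mixture), via [4-(benzyloxy)-3-methoxybenzylidene]triphenylphosphorane 13 (not isolated)
Conditions: 12, NaN(SiMe3)2, THF, 0 °C; then 10, −78 °C to rt
Reagents that add atoms: none
Why: Wittig olefination with a semi-stabilised benzyl ylide; the alkene geometry is irrelevant because the bond is hydrogenated next, and the centre α to the aldehyde is equatorial and thus already the thermodynamic one.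

Step 9
Reactants: 14 (2R,4R,6S)-4-(benzyloxy)-2-{2-[4-(benzyloxy)-3-methoxyphenyl]ethenyl}-6-(7-methoxy-2,2-diphenyl-1,3-benzodioxol-5-yl)oxane
Product: 15 5-{(2S,4R,6S)-4-hydroxy-6-[2-(4-hydroxy-3-methoxyphenyl)ethyl]oxan-2-yl}-3-methoxybenzene-1,2-diol (target)
Conditions: H2 (1 atm), 10% Pd/C, EtOAc/MeOH, rt
Reagents that add atoms: none
Why: Heterogeneous hydrogenation saturates the styrenyl alkene, and hydrogenolysis of the aryl benzyl ether, the secondary benzyl ether and the diphenylmethylene ketal should free the phenol, the C4 alcohol and the catechol; no stereocentre is touched.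

**Compound list**

1 | benzyl vinyl ether | C=COCc1ccccc1 | starting material
2 | ethyl chlorooxoacetate | CCOC(=O)C(=O)Cl | starting material
3 | ethyl 4-(benzyloxy)-4-chloro-2-oxobutanoate (racemic) | CCOC(=O)C(=O)CC(Cl)OCc1ccccc1 | intermediate
4 | ethyl (E)-4-(benzyloxy)-2-oxobut-3-enoate | CCOC(=O)C(=O)/C=C/OCc1ccccc1 | intermediate
5 | 3,4-dihydroxy-5-methoxybenzaldehyde | COc1cc(C=O)cc(O)c1O | starting material
6 | 7-methoxy-2,2-diphenyl-1,3-benzodioxole-5-carbaldehyde | COc1cc(C=O)cc2OC(c3ccccc3)(c3ccccc3)Oc12 | intermediate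
7 | 6-ethenyl-4-methoxy-2,2-diphenyl-1,3-benzodioxole | C=Cc1cc(OC)c2OC(c3ccccc3)(c3ccccc3)Oc2c1 | intermediate
8 | ethyl (2S,4S)-4-(benzyloxy)-2-(7-methoxy-2,2-diphenyl-1,3-benzodioxol-5-yl)-3,4-dihydro-2H-pyran-6-carboxylate | CCOC(=O)C1=C[C@@H](OCc2ccccc2)C[C@@H](c2cc(OC)c3OC(c4ccccc4)(c4ccccc4)Oc3c2)O1 | intermediate
9 | ethyl (2R,4S,6S)-4-(benzyloxy)-6-(7-methoxy-2,2-diphenyl-1,3-benzodioxol-5-yl)oxane-2-carboxylate | CCOC(=O)[C@H]1C[C@@H](OCc2ccccc2)C[C@@H](c2cc(OC)c3OC(c4ccccc4)(c4ccccc4)Oc3c2)O1 | intermediate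
10 | (2R,4S,6S)-4-(benzyloxy)-6-(7-methoxy-2,2-diphenyl-1,3-benzodioxol-5-yl)oxane-2-carbaldehyde | O=C[C@H]1C[C@@H](OCc2ccccc2)C[C@@H](c2cc(OC)c3OC(c4ccccc4)(c4ccccc4)Oc3c2)O1 | intermediate
11 | 4-(benzyloxy)-3-methoxybenzyl alcohol | COc1cc(CO)ccc1OCc1ccccc1 | starting material
12 | [4-(benzyloxy)-3-methoxybenzyl]triphenylphosphonium bromide | COc1cc(C[P+](c2ccccc2)(c2ccccc2)c2ccccc2)ccc1OCc1ccccc1.[Br-] | intermediate
13 | [4-(benzyloxy)-3-methoxybenzylidene]triphenylphosphorane | COc1cc(C=P(c2ccccc2)(c2ccccc2)c2ccccc2)ccc1OCc1ccccc1 | intermediate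
14 | (2R,4R,6S)-4-(benzyloxy)-2-{2-[4-(benzyloxy)-3-methoxyphenyl]ethenyl}-6-(7-methoxy-2,2-diphenyl-1,3-benzodioxol-5-yl)oxane (E/Z mixture) | COc1cc(C=C[C@H]2C[C@@H](OCc3ccccc3)C[C@@H](c3cc(OC)c4OC(c5ccccc5)(c5ccccc5)Oc4c3)O2)ccc1OCc1ccccc1 | intermediate
15 | 5-{(2S,4R,6S)-4-hydroxy-6-[2-(4-hydroxy-3-methoxyphenyl)ethyl]oxan-2-yl}-3-methoxybenzene-1,2-diol | COc1cc(CC[C@H]2C[C@@H](O)C[C@@H](c3cc(O)c(O)c(OC)c3)O2)ccc1O | target

**Step count**

Total: 9 steps. Longest linear sequence: 7 steps (5 → 6 → 7 → 8 → 9 → 10 → 14 → 15, that is steps 2, 3, 4, 5, 6, 8 and 9).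

**Steps most likely to fail, with fallbacks**

Step 4 (proposed new method). The styrene may be too weak a nucleophile for the push–pull oxadiene, so that cationic oligomerisation of 7 or decay of 4 outruns cycloaddition. The closure may also become stepwise and erode the cis relation or the enantioselectivity. The fallback is a Prins cyclisation by known chemistry; it sets out from aldehyde 6 and comes back to the route at aldehyde 10.
- Commercial (R)-tert-butyl(oxiran-2-ylmethoxy)diphenylsilane is opened at its terminal carbon with CH2=CHMgBr and catalytic CuI in THF to give (2R)-1-[(tert-butyldiphenylsilyl)oxy]pent-4-en-2-ol F1.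
- F1 and 6 are cyclised with BF3·OEt2 and AcOH in CH2Cl2. The chair oxocarbenium transition state places both substituents and the incoming acetate equatorial, which should give the all-cis (2R,4S,6S)-2-{[(tert-butyldiphenylsilyl)oxy]methyl}-6-(7-methoxy-2,2-diphenyl-1,3-benzodioxol-5-yl)oxan-4-yl acetate F2. The electron-rich aryl group sits on the aldehyde partner, so oxonia-Cope scrambling should not racemise the carbinol centre.
- Methanolysis (K2CO3, MeOH) gives (2R,4S,6S)-2-{[(tert-butyldiphenylsilyl)oxy]methyl}-6-(7-methoxy-2,2-diphenyl-1,3-benzodioxol-5-yl)oxan-4-ol F3.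
- Benzylation (NaH, BnBr, DMF) gives tert-butyl{[(2R,4S,6S)-4-(benzyloxy)-6-(7-methoxy-2,2-diphenyl-1,3-benzodioxol-5-yl)oxan-2-yl]methoxy}diphenylsilane F4.
- Bu4NF in THF gives [(2R,4S,6S)-4-(benzyloxy)-6-(7-methoxy-2,2-diphenyl-1,3-benzodioxol-5-yl)oxan-2-yl]methanol F5.
- Dess–Martin oxidation of F5 gives aldehyde 10, from which steps 8 and 9 follow unchanged.

Step 5. Hydrogenolysis of the allylic C4–O bond may compete with alkene reduction. Hydrogen may also add to the wrong face, because both ring substituents are pseudo-equatorial and shield their face only weakly. The fallback sets out from 8 and comes back at 9. Homogeneous hydrogenation with [Ir(cod)(PCy3)(py)]PF6 in CH2Cl2 under H2 does not cleave C–O bonds but may deliver hydrogen to either face. Stereocontrol is therefore moved from kinetic face selection to equilibration: the new centre is α to the ester, so NaOEt in EtOH should drain the axial-ester epimer ethyl (2S,4S,6S)-4-(benzyloxy)-6-(7-methoxy-2,2-diphenyl-1,3-benzodioxol-5-yl)oxane-2-carboxylate F6 into the all-equatorial ester 9.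

Step 9. The benzylic ring C–O bond at the ring B carbon may be hydrogenolysed while the slow secondary benzyl ether is still being removed, which would open the oxane; cleavage may also stall at partly protected stages. The fallback sets out from 14 and comes back at 15. Only the alkene is saturated over Rh/Al2O3 under H2 (as in step 5) to give (2S,4R,6S)-4-(benzyloxy)-2-{2-[4-(benzyloxy)-3-methoxyphenyl]ethyl}-6-(7-methoxy-2,2-diphenyl-1,3-benzodioxol-5-yl)oxane F7. The two benzyl ethers and the ketal are then removed without hydrogen, with BCl3 and pentamethylbenzene in CH2Cl2 at −78 °C, to give 15. These conditions are in use for debenzylation of C-aryl glycosides, which are also 2-aryloxanes.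

**Further compounds**

F1 | step 4 | (2R)-1-[(tert-butyldiphenylsilyl)oxy]pent-4-en-2-ol | CC(C)(C)[Si](OC[C@H](O)CC=C)(c1ccccc1)c1ccccc1
F2 | step 4 | (2R,4S,6S)-2-{[(tert-butyldiphenylsilyl)oxy]methyl}-6-(7-methoxy-2,2-diphenyl-1,3-benzodioxol-5-yl)oxan-4-yl acetate | CC(C)(C)[Si](OC[C@H]1C[C@@H](OC(C)=O)C[C@@H](c2cc(OC)c3OC(c4ccccc4)(c4ccccc4)Oc3c2)O1)(c1ccccc1)c1ccccc1
F3 | step 4 | (2R,4S,6S)-2-{[(tert-butyldiphenylsilyl)oxy]methyl}-6-(7-methoxy-2,2-diphenyl-1,3-benzodioxol-5-yl)oxan-4-ol | CC(C)(C)[Si](OC[C@H]1C[C@@H](O)C[C@@H](c2cc(OC)c3OC(c4ccccc4)(c4ccccc4)Oc3c2)O1)(c1ccccc1)c1ccccc1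
F4 | step 4 | tert-butyl{[(2R,4S,6S)-4-(benzyloxy)-6-(7-methoxy-2,2-diphenyl-1,3-benzodioxol-5-yl)oxan-2-yl]methoxy}diphenylsilane | CC(C)(C)[Si](OC[C@H]1C[C@@H](OCc2ccccc2)C[C@@H](c2cc(OC)c3OC(c4ccccc4)(c4ccccc4)Oc3c2)O1)(c1ccccc1)c1ccccc1
F5 | step 4 | [(2R,4S,6S)-4-(benzyloxy)-6-(7-methoxy-2,2-diphenyl-1,3-benzodioxol-5-yl)oxan-2-yl]methanol | OC[C@H]1C[C@@H](OCc2ccccc2)C[C@@H](c2cc(OC)c3OC(c4ccccc4)(c4ccccc4)Oc3c2)O1
F6 | step 5 | ethyl (2S,4S,6S)-4-(benzyloxy)-6-(7-methoxy-2,2-diphenyl-1,3-benzodioxol-5-yl)oxane-2-carboxylate | CCOC(=O)[C@@H]1C[C@@H](OCc2ccccc2)C[C@@H](c2cc(OC)c3OC(c4ccccc4)(c4ccccc4)Oc3c2)O1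
F7 | step 9 | (2S,4R,6S)-4-(benzyloxy)-2-{2-[4-(benzyloxy)-3-methoxyphenyl]ethyl}-6-(7-methoxy-2,2-diphenyl-1,3-benzodioxol-5-yl)oxane | COc1cc(CC[C@H]2C[C@@H](OCc3ccccc3)C[C@@H](c3cc(OC)c4OC(c5ccccc5)(c5ccccc5)Oc4c3)O2)ccc1OCc1ccccc1
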